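**Plan**

- Cuts (benzofuran numbering; ring A = benzo ring, ring B = trimethoxyphenyl): the O6 ester, then O1–C2 together with C3–H, then C3–C3a, then C5–allyl; on the ring B side the alkenyl C–B bond and the aryl–alkyne bond.
- Enabling feature: O1–C2 and C3–H are what addition of the C7a hydroxyl across a C2=C3 double bond gives, and C2 is benzylic to ring B, so protonation at C3 leaves a cation on which the ortho oxygen can close the five-membered ring.
- Forward: ring A is dressed first (pivalate on the later O6, then iodide and allyl at the later C5), ring B is extended to a (Z)-alkenyl boronate, the halves are joined at C3–C3a, the dihydrofuran ring is closed last and the ester is removed.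
- Stereochemistry: the E alkene comes from syn borylcupration and a stereoretentive coupling; C3 is set by face-selective protonation with a confined chiral imidodiphosphorimidate acid, and C2 follows as trans in the ring closure.

Key step: step 7

Assumption: the sense of induction of the confined acid on this substrate cannot be derived from precedent, so the acid is defined as the enantiomer that gives the (2S,3S) series, to be identified in a first run.

**Step 1**
Reactants: 1 4-bromoresorcinol (4-bromobenzene-1,3-diol)
Product: 2 4-bromo-3-hydroxyphenyl pivalate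
Conditions: PivCl (1.0 equiv, slow addition), pyridine (2 equiv), CH2Cl2, −30 to 0 °C
Reagents that add atoms: pivaloyl chloride, CC(C)(C)C(=O)Cl
Why: Nucleophile-catalysed O-acylation through the N-pivaloylpyridinium ion should take the hydroxyl para to bromine, because the other hydroxyl is flanked by bromine and hydrogen-bonded to it, and one equivalent of a bulky acyl donor limits diacylation.

**Step 2**
Reactants: 2 4-bromo-3-hydroxyphenyl pivalate
Product: 3 4-bromo-5-hydroxy-2-iodophenyl pivalate
Conditions: NIS (1.05 equiv), p-toluenesulfonic acid monohydrate (10 mol %), MeCN, 0 °C to rt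
Reagents that add atoms: N-iodosuccinimide, O=C1CCC(=O)N1I
Why: Electrophilic aromatic iodination should go para to the free hydroxyl (ortho to the ester oxygen), since one ortho position carries bromine and the other lies crowded between the two oxygens.

**Step 3**
Reactants: 3 4-bromo-5-hydroxy-2-iodophenyl pivalate; 4 allyltributylstannane
Product: 5 2-allyl-4-bromo-5-hydroxyphenyl pivalate
Conditions: Pd(PPh3)4 (5 mol %), CuI (10 mol %), DMF, 50 °C
Reagents that add atoms: none
Why: In this Migita–Kosugi–Stille coupling zerovalent palladium inserts into C–I far faster than into C–Br, so only the iodide is exchanged for allyl, and the neutral conditions spare the pivalate, the free phenol and the terminal position of the allyl double bond.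

**Step 4**
Reactants: 6 5-iodo-1,2,3-trimethoxybenzene; 7 propyne
Product: 8 1,2,3-trimethoxy-5-(prop-1-yn-1-yl)benzene
Conditions: PdCl2(PPh3)2 (2 mol %), CuI (4 mol %), Et3N, THF, propyne (1 M in THF, 2 equiv), sealed vessel, rt
Reagents that add atoms: none
Why: Sonogashira coupling of an aryl iodide with a terminal alkyne proceeds at room temperature, and an excess of the volatile alkyne is used.

**Step 5**
Reactants: 8 1,2,3-trimethoxy-5-(prop-1-yn-1-yl)benzene
Product: 9 (Z)-4,4,5,5-tetramethyl-2-[1-(3,4,5-trimethoxyphenyl)prop-1-en-2-yl]-1,3,2-dioxaborolane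
Conditions: B2pin2 (1.1 equiv), CuCl (5 mol %), P(p-tol)3 (6 mol %), NaOt-Bu (10 mol %), MeOH (2 equiv), THF, rt
Reagents that add atoms: bis(pinacolato)diboron, CC1(C)OB(OC1(C)C)B1OC(C)(C)C(C)(C)O1
Why: In this copper-catalysed formal hydroboration the Cu–Bpin species adds syn across the alkyne with copper on the aryl-bearing carbon and boron on the methyl-bearing carbon, and methanol cleaves the C–Cu bond with retention, so aryl and methyl end up cis (Z-boronate).

**Step 6**
Reactants: 5 2-allyl-4-bromo-5-hydroxyphenyl pivalate; 9 (Z)-4,4,5,5-tetramethyl-2-[1-(3,4,5-trimethoxyphenyl)prop-1-en-2-yl]-1,3,2-dioxaborolane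
Product: 10 (E)-2-allyl-5-hydroxy-4-[1-(3,4,5-trimethoxyphenyl)prop-1-en-2-yl]phenyl pivalate
Conditions: Pd(OAc)2 (3 mol %), SPhos (6 mol %), K3PO4 (3 equiv), THF/H2O 10:1, 60 °C
Reagents that add atoms: none
Why: Suzuki–Miyaura coupling keeps the alkene geometry (ring A replaces boron trans to ring B), the electron-rich biarylphosphine permits oxidative addition next to the phenoxide, and an aryl pivalate should tolerate aqueous phosphate at this temperature.

**Step 7**
Reactants: 10 (E)-2-allyl-5-hydroxy-4-[1-(3,4,5-trimethoxyphenyl)prop-1-en-2-yl]phenyl pivalate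
Product: 11 (2S,3S)-5-allyl-3-methyl-2-(3,4,5-trimethoxyphenyl)-2,3-dihydrobenzofuran-6-yl pivalate (trans)
Conditions: HN[P(=NSO2CF3)(O2C20H10Ar2)]2 with Ar = 3,5-(CF3)2C6H3 and O2C20H10Ar2 = 3,3'-diaryl-1,1'-binaphthalene-2,2'-diolate (5 mol %, enantiomer giving 11), toluene (0.02 M), −40 to −20 °C
Reagents that add atoms: none
Why: Proposed new method: the confined chiral acid should transfer its proton to C3 of the alkene, and the transient C2 benzylic cation, stabilised by ring B and paired in the pocket with the chiral anion, is captured by the neighbouring C7a hydroxyl, which returns its proton to the anion. The closest known reaction types are the racemic strong-acid cyclisation of 2-hydroxystilbenes to 2-aryl-2,3-dihydrobenzofurans and the asymmetric intramolecular hydroalkoxylation of alkenes by confined imidodiphosphorimidate acids, whose combination on a stilbene with a phenol nucleophile is untested. The dihydrofuran ring closes by O1–C2 bond formation in a mode that is formally 5-endo-trig with respect to C2=C3, which is permitted here because C–H bond formation runs ahead and oxygen adds to a planar cationic C2, not to an intact alkene terminus. C3 is set by the face of proton delivery inside the catalyst pocket, and C2 is set relative to C3 during ring closure, ring B going anti to the C3 methyl to give the trans isomer, which is also the more stable one. The step needs productive protonation at C3: protonation at C2 gives a more stabilised tertiary cation, but that cation has no ring closure open to it (a four-membered ring would result) and returns to alkene, and the pivaloyloxy group para to C3a tempers both its stability and the nucleophilicity of ring A. The terminal allyl alkene is far less basic than the stilbene and its neighbouring oxygen is acylated, so a second cyclisation cannot compete.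

**Step 8**
Reactants: 11 (2S,3S)-5-allyl-3-methyl-2-(3,4,5-trimethoxyphenyl)-2,3-dihydrobenzofuran-6-yl pivalate
Product: 12 (2S,3S)-5-allyl-3-methyl-2-(3,4,5-trimethoxyphenyl)-2,3-dihydrobenzofuran-6-ol (CNP0286233.1)
Conditions: K2CO3 (1.5 equiv), MeOH, rt; aq. NH4Cl work-up
Reagents that add atoms: none
Why: Base-mediated methanolysis (transesterification) of the aryl ester frees the C6 phenol, while neither stereocentre carries an acidic hydrogen and the allyl group is inert to carbonate.

**Compound list**

1 | 4-bromoresorcinol | Oc1ccc(Br)c(O)c1 | starting material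
2 | 4-bromo-3-hydroxyphenyl pivalate | CC(C)(C)C(=O)Oc1ccc(Br)c(O)c1 | intermediate
3 | 4-bromo-5-hydroxy-2-iodophenyl pivalate | CC(C)(C)C(=O)Oc1cc(O)c(Br)cc1I | intermediate
4 | allyltributylstannane | C=CC[Sn](CCCC)(CCCC)CCCC | starting material
5 | 2-allyl-4-bromo-5-hydroxyphenyl pivalate | C=CCc1cc(Br)c(O)cc1OC(=O)C(C)(C)C | intermediate
6 | 5-iodo-1,2,3-trimethoxybenzene | COc1cc(I)cc(OC)c1OC | starting material
7 | propyne | CC#C | starting material
8 | 1,2,3-trimethoxy-5-(prop-1-yn-1-yl)benzene | CC#Cc1cc(OC)c(OC)c(OC)c1 | intermediate
9 | (Z)-4,4,5,5-tetramethyl-2-[1-(3,4,5-trimethoxyphenyl)prop-1-en-2-yl]-1,3,2-dioxaborolane | COc1cc(/C=C(\C)B2OC(C)(C)C(C)(C)O2)cc(OC)c1OC | intermediate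
10 | (E)-2-allyl-5-hydroxy-4-[1-(3,4,5-trimethoxyphenyl)prop-1-en-2-yl]phenyl pivalate | C=CCc1cc(/C(C)=C/c2cc(OC)c(OC)c(OC)c2)c(O)cc1OC(=O)C(C)(C)C | intermediate
11 | (2S,3S)-5-allyl-3-methyl-2-(3,4,5-trimethoxyphenyl)-2,3-dihydrobenzofuran-6-yl pivalate | C=CCc1cc2c(cc1OC(=O)C(C)(C)C)O[C@H](c1cc(OC)c(OC)c(OC)c1)[C@H]2C | intermediate
12 | (2S,3S)-5-allyl-3-methyl-2-(3,4,5-trimethoxyphenyl)-2,3-dihydrobenzofuran-6-ol | C=CCc1cc2c(cc1O)O[C@H](c1cc(OC)c(OC)c(OC)c1)[C@H]2C | target

**Count**

Total steps: 8. Longest linear sequence: 6 (steps 1, 2, 3, 6, 7, 8); the ring B branch (steps 4, 5) joins at step 6.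

**Steps most likely to fail**

1. Step 7. Facial discrimination in the proton transfer may be insufficient. Reversible protonation at C2 may scramble the alkene geometry before the productive event. The cations may be diverted into intermolecular alkylation of ring A. Retro-addition through the same cation could erode the enantiomeric purity at long reaction times.
   Fallback (known chemistry), setting out from 10: cyclisation with an achiral strong acid (CF3SO3H, 5 mol %, CH2Cl2, −20 °C) should give the trans-dihydrobenzofuran as a racemate. The racemate consists of 11 and its mirror image (2R,3R)-5-allyl-3-methyl-2-(3,4,5-trimethoxyphenyl)-2,3-dihydrobenzofuran-6-yl pivalate F1. Preparative chromatography on a chiral stationary phase would remove F1, and the route is rejoined at 11.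

2. Step 1. Acylation may leak to the bromine-flanked hydroxyl, which is the more acidic one, or run on to the diester, so that the oxygen differentiation on which steps 2, 3 and 7 rest is lost.
   Fallback, setting out from 1: exhaustive pivaloylation (PivCl, pyridine, DMAP) would give 4-bromo-1,3-phenylene bis(2,2-dimethylpropanoate) F2. Stille coupling of F2 with 4 (Pd(PPh3)4, toluene, 100 °C) would give 4-allyl-1,3-phenylene bis(2,2-dimethylpropanoate) F3. Controlled methanolysis (K2CO3, 1 equiv, MeOH, −10 °C) should cleave the ester with no ortho substituent faster than the one next to the allyl group, giving 2-allyl-5-hydroxyphenyl pivalate F4. Ortho-bromination of the free phenol (NBS, cat. i-Pr2NH, CH2Cl2, −20 °C) has the para position blocked and the other ortho site crowded between the oxygens, so it should deliver 5, where the route is rejoined.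

3. Step 6. Oxidative addition next to the phenoxide may be slow enough for protodeboronation of the hindered alkenyl boronate and hydrolysis of the pivalate to take over.
   Fallback, setting out from 5 and 9 with the coupling roles exchanged: Miyaura borylation of 5 (B2pin2, PdCl2(dppf), KOAc, dioxane, 80 °C) would give 2-allyl-5-hydroxy-4-(4,4,5,5-tetramethyl-1,3,2-dioxaborolan-2-yl)phenyl pivalate F5. Ipso-iododeboronation of 9 with retention (NaOH, then I2, THF/H2O, 0 °C) would give (E)-5-(2-iodoprop-1-en-1-yl)-1,2,3-trimethoxybenzene F6. The reactive alkenyl iodide F6 should couple with F5 under mild conditions (Pd(PPh3)4, K3PO4, THF/H2O, 50 °C) with retention, and the route is rejoined at 10.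

**Further compounds**

F1 | step 7 | (2R,3R)-5-allyl-3-methyl-2-(3,4,5-trimethoxyphenyl)-2,3-dihydrobenzofuran-6-yl pivalate | C=CCc1cc2c(cc1OC(=O)C(C)(C)C)O[C@@H](c1cc(OC)c(OC)c(OC)c1)[C@@H]2C
F2 | step 1 | 4-bromo-1,3-phenylene bis(2,2-dimethylpropanoate) | CC(C)(C)C(=O)Oc1ccc(Br)c(OC(=O)C(C)(C)C)c1
F3 | step 1 | 4-allyl-1,3-phenylene bis(2,2-dimethylpropanoate) | C=CCc1ccc(OC(=O)C(C)(C)C)cc1OC(=O)C(C)(C)C
F4 | step 1 | 2-allyl-5-hydroxyphenyl pivalate | C=CCc1ccc(O)cc1OC(=O)C(C)(C)C
F5 | step 6 | 2-allyl-5-hydroxy-4-(4,4,5,5-tetramethyl-1,3,2-dioxaborolan-2-yl)phenyl pivalate | C=CCc1cc(B2OC(C)(C)C(C)(C)O2)c(O)cc1OC(=O)C(C)(C)C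
F6 | step 6 | (E)-5-(2-iodoprop-1-en-1-yl)-1,2,3-trimethoxybenzene | COc1cc(/C=C(\C)I)cc(OC)c1OC
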